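## Structural features

Wailupemycin H (35) is an unsymmetrical dimer: two 4-hydroxy-2-pyrones (ring A and ring B) are joined C3 to C3 by one methylene carbon. Ring A carries at C6 the C4 carbon of a 1-tetralone, and ring B carries at C6 the C1 carbon of a 4,5-dihydroxy-2-phenylnaphthalene. The tetralone has its C1 ketone peri to the C8 phenol, a quaternary phenyl carbinol at C3 and, directly next to it, the methine C4 that bears ring A; the two stereocentres are 3R,4S, with the C3 hydroxyl cis to ring A and the phenyl trans to it. The naphthol half has the same carbon skeleton as the tetralone half and is its dehydrated, aromatised form, so one intermediate can serve both halves. The same relationship is the main fragility: the β-hydroxy ketone loses water under acid or base (or cleaves by retro-aldol reaction), C4–H is benzylic and next to the pyrone, and the 4-hydroxypyrones are acidic, nucleophilic at C3 and able to leave a bis(pyronyl)methane again by retro-Michael reaction. The real difficulty is twofold: the vicinal quaternary/tertiary pair C3–C4 in a ring that is one elimination away from a naphthalene, and the joining of two almost identical pyrone nucleophiles through one carbon without homo-dimers. The key step uses the fact that C3 and C4 are flanked by the C1–C2 unit and that C1 and C4 sit on the two ortho positions (C8a, C4a) of the phenol ring: when C1 is tied through oxygen to the carboxyl-level carbon on C4 (the future C6 of ring A), the atoms C4, carboxyl C, O, C1, C2, C3 form an allyl vinyl ether, and a [3,3] shift makes the C3–C4 bond, turns the lactone into the carbocycle and leaves the C1=C2 alkene as the handle for the ketone.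

## Logic of the disconnections

35 from 34. Only the two aryl O–CH2Ph bonds are broken in the last operation. They are kept until then because a free peri-dihydroxynaphthalene would compete as a carbon nucleophile while the pyrones are joined. The gain is that 34 carries one kind of protecting group only. The demand is a neutral release that spares the aryl ketone, the tertiary benzylic alcohol and both pyrones.

34 from 29, 30 and 31. Both C–C bonds at the bridging methylene are cut (C3 of ring A–CH2 and CH2–C3 of ring B). Each pyrone C3 is a soft carbon nucleophile and the bridge is at the aldehyde oxidation level, so a one-carbon electrophile is the natural partner. The cut gives two halves of identical carbon skeleton plus 31. The demand is hetero-selectivity: the electrophile must be installed on one half (32, then 33) before the other half is offered, and the medium must stay near neutral because 29 dehydrates.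

30 from 29. No carbon–carbon bond is cut; the C3–O bond and two C–H bonds are restored, so 30 is the dehydrated, aromatised form of 29. This removes a separate synthesis of the second half at the cost of one step. The only demand is complete elimination.

29 from 25 through 28 and 27. The C3–O bond to the 4-methoxybenzyl group and the C1=O group are traced back to a tertiary ether and a C1=C2 alkene. The ketone is placed late because, once present, it makes the C3 oxygen a β-leaving group under base, whereas the alkene is inert to the enolate chemistry that builds ring A. The demands are Markovnikov delivery of oxygen to benzylic C1 without touching ring A, a neutral oxidation and a neutral ether cleavage.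

25 from 19 and 20 through 23. Ring A is cut at O1–C2 (closed through 24) and at the bond between the carboxyl carbon of 19 and the γ-carbon of 20. This reduces ring A to the carboxylic acid that the key step delivers. The demand is that acylation outruns deprotonation at the benzylic carbon next to the acyl group, since loss of the β-alkoxy group from there would aromatise the ring.

19 from 16 (key step). The C3–C4 bond is cut and the C1–O bond remade, which turns the carbocycle back into the six-membered lactone. Two adjacent stereocentres, one quaternary, are exchanged for one secondary carbinol centre and one alkene geometry. The demand is a concerted, suprafacial shift: the C1–O bond, benzylic and vinylogous to an enol ether, must not ionise, and the enolate must be silylated (17) before it can fragment.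

16 from 12 through 13. The lactone acyl C–O bond is opened and its carbonyl carbon taken back to a primary alcohol; the carbinol C–H bond is taken back to the ketone of 12. The lactone carbonyl is introduced last because an arylacetic ester CH2 beside the ynone or the β-alkoxy enone would be acidic enough to add to it and close a naphthol ring. The gain is that the single stereocentre comes from a catalytic reduction. The demands are hydride delivery to one face of a hindered vinylogous ester, and an acid-free oxidant that takes the primary alcohol to the lactone without touching the secondary allylic carbinol or the enol ether.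

12 from 10 and 11; 10 from 6 and 7. The enol ether C–O bond is cut (conjugate addition of 11 to the ynone), then the bond between the carbonyl carbon and the alkyne (addition of 8 to 6). The ynone is the intermediate from which the E enol ether is available under thermodynamic control. The gain is three simple components. The demands are the E geometry, on which C3 depends, and a single addition of 8, secured by the persistence of 9.

6 from 3 and 4; 3 from 1 and 2. The benzylic C–C bond and the lactone C–O bond are cut (lateral metalation of 3 to 5, hydroxymethylation, ring closure), then the benzyl O–C bond. The 1,2,3-substitution pattern of the phenol ring is bought with 1. The demand is metalation at the methyl group only.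

## Other disconnections considered

Alternative 1: The cut removes every C–C bond of the free tetralone–pyrone monomer A1 at once, back to one benzoic acid A2 starter and seven malonate units from malonic acid A3. In the forward direction a reconstituted aromatic polyketide synthase (ketosynthase with chain-length factor, acyl carrier protein, NADPH-dependent ketoreductase, benzoate–carrier-protein ligase, malonyl transacylase) performs seven decarboxylative Claisen condensations. The chain then folds: the phenol ring closes, the tetralone closes at C3–C4 with both stereocentres, and lactonisation to ring A releases A1.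
- In its favour: one aqueous pot, no protecting groups, and both stereocentres set by the folding. On step count it is clearly better than the chosen plan, which needs twelve steps to the protected monomer 29. The end game would be the same (dehydration of part of A1 to the naphthol A4, one-carbon coupling with 4), so there it is the equal of the chosen plan.
- Against it here: the cyclisations after chain assembly are largely spontaneous, so folding regiochemistry and C3/C4 configuration are not under the chemist's control and shunt products must be separated. Purified proteins and stoichiometric cofactors limit the scale. A1 and A4 arrive with all phenols free, so the final coupling must distinguish pyrone C3 from the electron-rich naphthalenediol carbons without help.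
- Comparison: structurally the same bonds are made but no intermediate has differentiated hydroxyls. Mechanistically it is enzyme-templated folding against a substrate-controlled sigmatropic transfer whose outcome can be predicted and corrected. The alternative wins on step economy; the chosen plan wins on control and throughput.

Alternative 2: The cut is at two bonds of the naphthalene of the ring-B half, C8a–C1 and C2–C3 (naphthalene numbering), back to the aroyl sulfoxonium ylide A6 and the pyronyl phenyl alkyne A7. With [Cp*RhCl2]2 and AgSbF6 (trivalent rhodium) the ortho C–H of A6 is metalated, A7 inserts (C8a–C1), a rhodium carbene forms at the ylide carbon with loss of the sulfoxide, and migratory insertion (C2–C3) followed by tautomerisation gives the naphthol A5.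
- In its favour: a convergent, redox-neutral annulation delivers the fully substituted naphthol with the pyrone already attached. It consumes no enantioenriched material for the achiral half, a point on which it is better than the chosen plan, and it is at least its equal in convergence.
- Against it here: A7 carries two different sp2 substituents, and the product needs the pyronyl carbon bonded to the arene and the phenyl carbon bonded to the carbene carbon; that bias is not obvious. The pyrone oxygens can bind the cationic metal, and the pyrone O-benzyl group must be removed afterwards.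
- Comparison: it addresses only the half without stereocentres, so the tetralone half still needs the sigmatropic route, after which the naphthol is one dehydration away (step 13). On step economy it adds about five operations (A6, A7, annulation, unmasking) where the chosen plan uses one. Mechanistically it is organometallic C–H functionalisation against an acid-catalysed dehydration: more elegant, with more that can go astray.

Alternative 3: The cut is at the C3–C4 bond of both pyrones, so that the bridge, both C3 atoms and both C2 carbonyls come from di-tert-butyl glutarate A9; the partners are the naphthylpropioloyl chloride A10 and the arylbutynoyl chloride A11. The bis-enolate of A9 (LiN(iPr)2) is C-acylated by A10 and, after re-enolisation, by A11 to give the diacylglutarate A8. Later each tert-butyl ester carbonyl closes onto its ynone (6-endo, with loss of the tert-butyl group) to form rings A and B.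
- In its favour: the methylene bridge is present from the start, so the hetero-coupling problem of step 14 does not arise. Here the alternative is better than the chosen plan, and the assembly is highly convergent.
- Against it here: the mono-acylated β-keto ester is far more acidic than A9 and quenches remaining enolate, so an unsymmetrical double acylation in one pot tends toward statistical mixtures, and ynoyl chlorides are also conjugate acceptors. After the bispyrone is made, the tetralone must still be built from the aryl bromide arm. That creates C3 and C4 late, on an acidic, fully functionalised bispyrone, with no evident source of absolute control and with the aromatisation-prone aldol exposed to base. A10 itself needs a multi-step naphthalene synthesis.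
- Comparison: structurally it is strong for the bispyrone core and weak for the stereo-pair. Mechanistically it relies on enolate acylation and ionic cyclisation against a stereospecific pericyclic transfer. The step count could be similar if the double acylation behaved, but the stereochemical problem is postponed, not solved.

Key step: step 7

Remark: in step 5 the twisted 2,6-disubstituted aryl group is assumed to act as the larger ketone substituent; the enantiomer of the oxazaborolidine is chosen so that the S carbinol is formed.
Remark: the stereochemistry was re-derived from the boat geometry: S at the lactone carbinol of 16 with the E enol ether leads to 1S,2R in 19 (3R,4S in tetralone numbering), so the precursor and product structures needed no correction. The C4 descriptor changes between 28 (R) and 29 (S) only because ligand priorities change.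
Remark: 10 is written open-chain; it equilibrates with its lactol, the O-protonated form of 9.
Remark: an indanone ring-cleavage entry (2-oximation, Beckmann fragmentation) was set aside because it would leave the carboxyl on the ring and a nitrile on the side chain, the reverse of what the lactone needs.

## Steps

Step 1
Reactants: 1 ethyl 2-hydroxy-6-methylbenzoate; 2 benzyl bromide
Product: 3 ethyl 2-(benzyloxy)-6-methylbenzoate
Conditions: K2CO3, DMF, 60 °C
Reagents that add atoms: benzyl bromide 2, BrCc1ccccc1
Why: Williamson O-alkylation of the salicylate phenol; benzyl is chosen because it survives the bases, the borane, the radical hydration and the quinone oxidant used later and leaves by neutral hydrogenolysis.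

Step 2
Reactants: 3 ethyl 2-(benzyloxy)-6-methylbenzoate; 4 formaldehyde (gas from cracked paraformaldehyde)
Product: 6 8-(benzyloxy)isochroman-1-one, via lithium dienolate 5 (not isolated)
Conditions: LiN(iPr)2, THF, −78 °C; CH2O (g); −78 °C → rt; H2O
Reagents that add atoms: formaldehyde 4, C=O
Why: Lateral lithiation of the ortho-toluate gives the o-quinodimethane enolate, which is hydroxymethylated at the benzylic carbon; the alkoxide then closes onto the neighbouring ethyl ester (toluate-anion route to 3,4-dihydroisocoumarins).

Step 3
Reactants: 6 8-(benzyloxy)isochroman-1-one; 7 phenylacetylene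
Product: 10 1-[2-(benzyloxy)-6-(2-hydroxyethyl)phenyl]-3-phenylprop-2-yn-1-one, via lithium phenylacetylide 8 (not isolated), via lithium lactolate 9 (not isolated)
Conditions: 7, n-BuLi, THF, −78 °C; then 6, −78 °C; AcOH, −78 °C → rt
Reagents that add atoms: phenylacetylene 7, C#Cc1ccccc1
Why: Acetylide addition to a lactone; the tetrahedral lithium lactolate persists at −78 °C, so a second addition cannot occur, and protonation releases the hydroxy ynone.

Step 4
Reactants: 10 1-[2-(benzyloxy)-6-(2-hydroxyethyl)phenyl]-3-phenylprop-2-yn-1-one; 11 4-methoxybenzyl alcohol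
Product: 12 (2E)-1-[2-(benzyloxy)-6-(2-hydroxyethyl)phenyl]-3-[(4-methoxybenzyl)oxy]-3-phenylprop-2-en-1-one
Conditions: 11 (5 equiv), PMe3 (15 mol %), CH2Cl2, 0 °C → rt
Reagents that add atoms: 4-methoxybenzyl alcohol 11, COc1ccc(CO)cc1
Why: Phosphine-catalysed oxa-Michael addition of an alcohol to an ynone; reversible addition to the push–pull alkene should let the product settle on the E isomer (alkoxy oxygen anti to the acyl group). The substrate's own primary hydroxyl cannot reach the β-carbon and is outcompeted by the excess of 11, and no acidic arylacetate CH2 is present to close a naphthol.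

Step 5
Reactants: 12 (2E)-1-[2-(benzyloxy)-6-(2-hydroxyethyl)phenyl]-3-[(4-methoxybenzyl)oxy]-3-phenylprop-2-en-1-one
Product: 13 (1S,2E)-1-[2-(benzyloxy)-6-(2-hydroxyethyl)phenyl]-3-[(4-methoxybenzyl)oxy]-3-phenylprop-2-en-1-ol
Conditions: 1-methyl-3,3-diphenyltetrahydro-1H,3H-pyrrolo[1,2-c][1,3,2]oxazaborole (0.5 equiv, the antipode that furnishes the 1S product), BH3·SMe2 (2.5 equiv), THF, −20 °C; MeOH; pH 8 buffer
Reagents that add atoms: none
Why: Corey–Bakshi–Shibata reduction; with the twisted aryl group as the large substituent and the flat alkoxyvinyl group as the small one, the chosen catalyst enantiomer should deliver hydride to give the S carbinol. The first equivalent of borane is taken up by the primary hydroxyl, and the basic work-up protects the acid-labile 3-alkoxyallyl alcohol.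

Step 6
Reactants: 13 (1S,2E)-1-[2-(benzyloxy)-6-(2-hydroxyethyl)phenyl]-3-[(4-methoxybenzyl)oxy]-3-phenylprop-2-en-1-ol
Product: 16 (1S)-8-(benzyloxy)-1-{(E)-2-[(4-methoxybenzyl)oxy]-2-phenylethenyl}isochroman-3-one, via hydroxy aldehyde 14 (not isolated), via lactol 15 (not isolated)
Conditions: [Cu(MeCN)4]OTf (10 mol %), 2,2'-bipyridine (10 mol %), TEMPO (2,2,6,6-tetramethylpiperidin-1-oxyl, 10 mol %), N-methylimidazole (20 mol %), air, MeCN, rt
Reagents that add atoms: none
Why: Copper/nitroxyl aerobic oxidative lactonisation of a diol; the catalyst oxidises only the unhindered primary alcohol, the aldehyde is trapped as the six-membered lactol, and this is oxidised on to the lactone in a base-buffered, acid-free medium.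

Step 7
Reactants: 16 (1S)-8-(benzyloxy)-1-{(E)-2-[(4-methoxybenzyl)oxy]-2-phenylethenyl}isochroman-3-one
Product: 19 (1S,2R)-5-(benzyloxy)-2-[(4-methoxybenzyl)oxy]-2-phenyl-1,2-dihydronaphthalene-1-carboxylic acid, via silyl ketene acetal 17 (not isolated), via trimethylsilyl ester 18 (not isolated)
Conditions: Me3SiCl/Et3N, toluene–THF, −78 °C; LiN(SiMe3)2 added last; −78 °C → rt; pH 6 buffer, 0 °C
Reagents that add atoms: none
Why: Ireland–Claisen rearrangement: deprotonation at C4 of the lactone in the presence of Me3SiCl gives the cyclic O-silyl ketene acetal 17, whose array C4=C(OSi)–O–C1–CH=C(OR)Ph undergoes a concerted [3,3] shift that forms the C3–C4 bond (tetralone numbering) as the C1–O bond breaks, and mild aqueous work-up hydrolyses the silyl ester 18 to 19. The closest known reaction type is the rearrangement of silyl ketene acetals of vinyl-substituted lactones to cycloalkene carboxylic acids through a boat transition state. One ring closes, the six-membered carbocycle, by a ring-neutral pericyclic change of the six-membered lactone into the 1,2-dihydronaphthalene; the boat is imposed because C1 and C4 are tied together by the two arene carbons and the ketene acetal geometry is fixed inside the ring. C3 is controlled by the S carbinol centre together with the E enol ether: bond breaking at C1 and bond making at C3 occur on the same face of the allyl unit, which turns the phenyl group toward the arene bridge and the ether oxygen toward the departing carboxyl bridge (3R). C4 is controlled by the boat itself: the new bond enters the ketene acetal face on which the vinyl group stands, so the carboxyl ends cis to the C3 oxygen and trans to phenyl (4S). The step needs the concerted path to beat heterolysis of the C1–O bond and 1,4-elimination of the lithium enolate to an o-quinodimethane, both of which would erase the C1 information; silylation at −78 °C as the enolate forms, a weakly polar medium and the absence of Lewis acids should secure this. The benzyloxy group peri to C1 forces the vinyl substituent pseudo-axial (allylic 1,3-strain), the geometry the shift requires, and the alkoxy group on the allyl terminus should lower the barrier so that the shift proceeds near room temperature.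

Step 8
Reactants: 19 (1S,2R)-5-(benzyloxy)-2-[(4-methoxybenzyl)oxy]-2-phenyl-1,2-dihydronaphthalene-1-carboxylic acid; 20 2,2,6-trimethyl-4H-1,3-dioxin-4-one
Product: 23 6-{2-[(1S,2R)-5-(benzyloxy)-2-[(4-methoxybenzyl)oxy]-2-phenyl-1,2-dihydronaphthalen-1-yl]-2-oxoethyl}-2,2-dimethyl-4H-1,3-dioxin-4-one, via acyl imidazole 21 (not isolated), via lithium dienolate 22 (not isolated)
Conditions: 19, 1,1'-carbonyldiimidazole, THF, rt; added to 20/LiN(SiMe3)2 (2.4 equiv), THF, −78 °C; AcOH, −78 °C
Reagents that add atoms: 2,2,6-trimethyl-4H-1,3-dioxin-4-one 20, CC1=CC(=O)OC(C)(C)O1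
Why: γ-Acylation of a dioxinone dienolate by an acyl imidazole (crossed Claisen condensation); the second equivalent of dienolate deprotonates the new 1,3-dicarbonyl unit, which shields the benzylic C–H from enolisation and the β-alkoxy group from elimination. Acid 19 is used at once because its carboxyl sits cis to the ionisable tertiary ether.

Step 9
Reactants: 23 6-{2-[(1S,2R)-5-(benzyloxy)-2-[(4-methoxybenzyl)oxy]-2-phenyl-1,2-dihydronaphthalen-1-yl]-2-oxoethyl}-2,2-dimethyl-4H-1,3-dioxin-4-one
Product: 25 6-[(1R,2R)-5-(benzyloxy)-2-[(4-methoxybenzyl)oxy]-2-phenyl-1,2-dihydronaphthalen-1-yl]-4-hydroxy-2H-pyran-2-one, via acylketene 24 (not isolated)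
Conditions: toluene, 2,6-lutidine (1.5 equiv), 100 °C
Reagents that add atoms: none
Why: Thermal retro-[4+2] loss of acetone from the dioxinone gives the acylketene, which is captured by its own enol oxygen to close the 4-hydroxy-2-pyrone (ring A); the lutidine keeps the new acidic pyrone from catalysing ionisation of the allylic tertiary ether.

Step 10
Reactants: 25 6-[(1R,2R)-5-(benzyloxy)-2-[(4-methoxybenzyl)oxy]-2-phenyl-1,2-dihydronaphthalen-1-yl]-4-hydroxy-2H-pyran-2-one
Product: 27 6-[(1R,2R)-5-(benzyloxy)-4-hydroxy-2-[(4-methoxybenzyl)oxy]-2-phenyl-1,2,3,4-tetrahydronaphthalen-1-yl]-4-hydroxy-2H-pyran-2-one (both C4 epimers), via benzylic hydroperoxide 26 (not isolated)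
Conditions: Co(acac)2 (20 mol %), PhSiH3, O2 (1 atm), THF/iPrOH, rt; then PPh3
Reagents that add atoms: dioxygen, O=O
Why: Mukaiyama hydration: hydrogen-atom transfer from the cobalt hydride to C2 gives the benzylic C1 radical, which is trapped by oxygen (Markovnikov). The divalent-cobalt system is chosen because it leaves electron-poor conjugated alkenes such as the pyrone alone, and the configuration of the new carbinol is irrelevant.

Step 11
Reactants: 27 6-[(1R,2R)-5-(benzyloxy)-4-hydroxy-2-[(4-methoxybenzyl)oxy]-2-phenyl-1,2,3,4-tetrahydronaphthalen-1-yl]-4-hydroxy-2H-pyran-2-one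
Product: 28 (3R,4R)-8-(benzyloxy)-4-(4-hydroxy-2-oxo-2H-pyran-6-yl)-3-[(4-methoxybenzyl)oxy]-3-phenyl-3,4-dihydronaphthalen-1(2H)-one
Conditions: MnO2, CH2Cl2, rt
Reagents that add atoms: none
Why: Heterogeneous oxidation of a benzylic alcohol by manganese dioxide under neutral conditions; the free 4-hydroxypyrone and the base-labile β-alkoxy ketone product should be left alone.

Step 12
Reactants: 28 (3R,4R)-8-(benzyloxy)-4-(4-hydroxy-2-oxo-2H-pyran-6-yl)-3-[(4-methoxybenzyl)oxy]-3-phenyl-3,4-dihydronaphthalen-1(2H)-one
Product: 29 (3R,4S)-8-(benzyloxy)-3-hydroxy-4-(4-hydroxy-2-oxo-2H-pyran-6-yl)-3-phenyl-3,4-dihydronaphthalen-1(2H)-one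
Conditions: DDQ (2,3-dichloro-5,6-dicyano-1,4-benzoquinone), CH2Cl2/pH 7 buffer (10:1), 0 °C → rt
Reagents that add atoms: none
Why: Oxidative cleavage of the 4-methoxybenzyl ether by hydride abstraction and hydrolysis; the benzyl ether, ketone and pyrone are inert, and the buffer guards the β-hydroxy ketone against dehydration.

Step 13
Reactants: 29 (3R,4S)-8-(benzyloxy)-3-hydroxy-4-(4-hydroxy-2-oxo-2H-pyran-6-yl)-3-phenyl-3,4-dihydronaphthalen-1(2H)-one
Product: 30 6-[5-(benzyloxy)-4-hydroxy-2-phenylnaphthalen-1-yl]-4-hydroxy-2H-pyran-2-one
Conditions: TsOH·H2O (10 mol %), toluene, 80 °C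
Reagents that add atoms: none
Why: Acid-catalysed dehydration of the tertiary benzylic β-hydroxy ketone and tautomerisation to the 1-naphthol, driven by aromatisation; part of 29 thereby supplies the second half.

Step 14
Reactants: 29 (3R,4S)-8-(benzyloxy)-3-hydroxy-4-(4-hydroxy-2-oxo-2H-pyran-6-yl)-3-phenyl-3,4-dihydronaphthalen-1(2H)-one; 31 N,N-dimethylmethyleneiminium iodide; 30 6-[5-(benzyloxy)-4-hydroxy-2-phenylnaphthalen-1-yl]-4-hydroxy-2H-pyran-2-one
Product: 34 O,O-dibenzyl wailupemycin H (benzyl on the tetralone C8 oxygen; benzyl on the naphthalene C5 oxygen), via Mannich base 32 (not isolated), via methylenepyrandione 33 (not isolated)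
Conditions: 29, 31 (1.0 equiv), MeCN, 0 °C → rt; then 30 (1.3 equiv), NaOAc, 45 °C
Reagents that add atoms: N,N-dimethylmethyleneiminium iodide 31, C[N+](C)=C.[I-]
Why: Mannich aminomethylation at C3 of ring A, then elimination of dimethylamine to the 3-methylenepyran-2,4-dione and conjugate addition of the pyrone C3 of 30 (Mannich-base alkylation of a 1,3-dicarbonyl nucleophile). Generating the electrophile from one half before the other is added enforces the hetero-coupling, and the acetate buffer keeps the β-hydroxy ketone intact.

Step 15
Reactants: 34 O,O-dibenzyl wailupemycin H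
Product: 35 wailupemycin H
Conditions: H2 (1 atm), 10% Pd/C, EtOAc/MeOH, rt
Reagents that add atoms: none
Why: Hydrogenolysis of the two aryl benzyl ethers on palladium metal under neutral conditions, the mildest release for a product whose β-hydroxy ketone dehydrates with acid or base; aryl benzyl ethers should cleave faster than the hydrogen-bonded aryl ketone or the pyrones are reduced.

## Compound list

1 | ethyl 2-hydroxy-6-methylbenzoate | CCOC(=O)c1c(C)cccc1O | starting material
2 | benzyl bromide | BrCc1ccccc1 | starting material
3 | ethyl 2-(benzyloxy)-6-methylbenzoate | CCOC(=O)c1c(C)cccc1OCc1ccccc1 | intermediate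
4 | formaldehyde (monomer from cracked paraformaldehyde) | C=O | starting material
5 | lithium dienolate of 3 (o-quinodimethane form, lithiated at the benzylic methyl) | CCOC(O[Li])=C1C(=C)C=CC=C1OCc1ccccc1 | intermediate (not isolated)
6 | 8-(benzyloxy)isochroman-1-one | O=C1OCCc2cccc(OCc3ccccc3)c12 | intermediate
7 | phenylacetylene | C#Cc1ccccc1 | starting material
8 | lithium phenylacetylide | [Li]C#Cc1ccccc1 | intermediate (not isolated)
9 | lithium 8-(benzyloxy)-1-(phenylethynyl)isochroman-1-olate | [Li]OC1(C#Cc2ccccc2)OCCc2cccc(OCc3ccccc3)c12 | intermediate (not isolated)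
10 | 1-[2-(benzyloxy)-6-(2-hydroxyethyl)phenyl]-3-phenylprop-2-yn-1-one | OCCc1cccc(OCc2ccccc2)c1C(=O)C#Cc1ccccc1 | intermediate
11 | 4-methoxybenzyl alcohol | COc1ccc(CO)cc1 | starting material
12 | (2E)-1-[2-(benzyloxy)-6-(2-hydroxyethyl)phenyl]-3-[(4-methoxybenzyl)oxy]-3-phenylprop-2-en-1-one | OCCc1cccc(OCc2ccccc2)c1C(=O)/C=C(/OCc1ccc(OC)cc1)c1ccccc1 | intermediate
13 | (1S,2E)-1-[2-(benzyloxy)-6-(2-hydroxyethyl)phenyl]-3-[(4-methoxybenzyl)oxy]-3-phenylprop-2-en-1-ol | OCCc1cccc(OCc2ccccc2)c1[C@@H](O)/C=C(/OCc1ccc(OC)cc1)c1ccccc1 | intermediate
14 | 2-{3-(benzyloxy)-2-[(1S,2E)-1-hydroxy-3-[(4-methoxybenzyl)oxy]-3-phenylprop-2-en-1-yl]phenyl}acetaldehyde | O=CCc1cccc(OCc2ccccc2)c1[C@@H](O)/C=C(/OCc1ccc(OC)cc1)c1ccccc1 | intermediate (not isolated)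
15 | (1S)-8-(benzyloxy)-1-{(E)-2-[(4-methoxybenzyl)oxy]-2-phenylethenyl}isochroman-3-ol (both C3 epimers) | OC1Cc2cccc(OCc3ccccc3)c2[C@H](/C=C(/OCc2ccc(OC)cc2)c2ccccc2)O1 | intermediate (not isolated)
16 | (1S)-8-(benzyloxy)-1-{(E)-2-[(4-methoxybenzyl)oxy]-2-phenylethenyl}isochroman-3-one (key-step precursor) | O=C1Cc2cccc(OCc3ccccc3)c2[C@H](/C=C(/OCc2ccc(OC)cc2)c2ccccc2)O1 | intermediate
17 | (1S)-8-(benzyloxy)-1-{(E)-2-[(4-methoxybenzyl)oxy]-2-phenylethenyl}-3-(trimethylsilyloxy)-1H-isochromene | C[Si](C)(C)OC1=Cc2cccc(OCc3ccccc3)c2[C@H](/C=C(/OCc2ccc(OC)cc2)c2ccccc2)O1 | intermediate (not isolated)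
18 | trimethylsilyl (1S,2R)-5-(benzyloxy)-2-[(4-methoxybenzyl)oxy]-2-phenyl-1,2-dihydronaphthalene-1-carboxylate | C1=C[C@](OCc2ccc(OC)cc2)(c2ccccc2)[C@@H](C(=O)O[Si](C)(C)C)c2cccc(OCc3ccccc3)c12 | intermediate (not isolated)
19 | (1S,2R)-5-(benzyloxy)-2-[(4-methoxybenzyl)oxy]-2-phenyl-1,2-dihydronaphthalene-1-carboxylic acid (key-step product; carboxyl cis to the ether oxygen) | C1=C[C@](OCc2ccc(OC)cc2)(c2ccccc2)[C@@H](C(O)=O)c2cccc(OCc3ccccc3)c12 | intermediate
20 | 2,2,6-trimethyl-4H-1,3-dioxin-4-one | CC1=CC(=O)OC(C)(C)O1 | starting material
21 | [(1S,2R)-5-(benzyloxy)-2-[(4-methoxybenzyl)oxy]-2-phenyl-1,2-dihydronaphthalen-1-yl](1H-imidazol-1-yl)methanone | C1=C[C@](OCc2ccc(OC)cc2)(c2ccccc2)[C@@H](C(=O)n2ccnc2)c2cccc(OCc3ccccc3)c12 | intermediate (not isolated)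
22 | lithium dienolate of 20 (2,2-dimethyl-6-methylidene-1,3-dioxin-4-olate) | [Li]OC1=CC(=C)OC(C)(C)O1 | intermediate (not isolated)
23 | 6-{2-[(1S,2R)-5-(benzyloxy)-2-[(4-methoxybenzyl)oxy]-2-phenyl-1,2-dihydronaphthalen-1-yl]-2-oxoethyl}-2,2-dimethyl-4H-1,3-dioxin-4-one | C1=C[C@](OCc2ccc(OC)cc2)(c2ccccc2)[C@@H](C(=O)CC2=CC(=O)OC(C)(C)O2)c2cccc(OCc3ccccc3)c12 | intermediate
24 | 5-[(1S,2R)-5-(benzyloxy)-2-[(4-methoxybenzyl)oxy]-2-phenyl-1,2-dihydronaphthalen-1-yl]-3,5-dioxopent-1-en-1-one (acylketene) | C1=C[C@](OCc2ccc(OC)cc2)(c2ccccc2)[C@@H](C(=O)CC(=O)C=C=O)c2cccc(OCc3ccccc3)c12 | intermediate (not isolated)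
25 | 6-[(1R,2R)-5-(benzyloxy)-2-[(4-methoxybenzyl)oxy]-2-phenyl-1,2-dihydronaphthalen-1-yl]-4-hydroxy-2H-pyran-2-one (same spatial arrangement as 19) | C1=C[C@](OCc2ccc(OC)cc2)(c2ccccc2)[C@@H](c2cc(O)cc(=O)o2)c2cccc(OCc3ccccc3)c12 | intermediate
26 | 6-[(1R,2R)-5-(benzyloxy)-4-hydroperoxy-2-[(4-methoxybenzyl)oxy]-2-phenyl-1,2,3,4-tetrahydronaphthalen-1-yl]-4-hydroxy-2H-pyran-2-one (both C4 epimers) | OOC1C[C@](OCc2ccc(OC)cc2)(c2ccccc2)[C@@H](c2cc(O)cc(=O)o2)c2cccc(OCc3ccccc3)c12 | intermediate (not isolated)
27 | 6-[(1R,2R)-5-(benzyloxy)-4-hydroxy-2-[(4-methoxybenzyl)oxy]-2-phenyl-1,2,3,4-tetrahydronaphthalen-1-yl]-4-hydroxy-2H-pyran-2-one (both C4 epimers) | OC1C[C@](OCc2ccc(OC)cc2)(c2ccccc2)[C@@H](c2cc(O)cc(=O)o2)c2cccc(OCc3ccccc3)c12 | intermediate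
28 | (3R,4R)-8-(benzyloxy)-4-(4-hydroxy-2-oxo-2H-pyran-6-yl)-3-[(4-methoxybenzyl)oxy]-3-phenyl-3,4-dihydronaphthalen-1(2H)-one | O=C1C[C@](OCc2ccc(OC)cc2)(c2ccccc2)[C@@H](c2cc(O)cc(=O)o2)c2cccc(OCc3ccccc3)c21 | intermediate
29 | (3R,4S)-8-(benzyloxy)-3-hydroxy-4-(4-hydroxy-2-oxo-2H-pyran-6-yl)-3-phenyl-3,4-dihydronaphthalen-1(2H)-one | O=C1C[C@](O)(c2ccccc2)[C@@H](c2cc(O)cc(=O)o2)c2cccc(OCc3ccccc3)c21 | intermediate
30 | 6-[5-(benzyloxy)-4-hydroxy-2-phenylnaphthalen-1-yl]-4-hydroxy-2H-pyran-2-one | O=c1cc(O)cc(-c2c(-c3ccccc3)cc(O)c3c(OCc4ccccc4)cccc23)o1 | intermediate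
31 | N,N-dimethylmethyleneiminium iodide | C[N+](C)=C.[I-] | starting material
32 | (3R,4S)-8-(benzyloxy)-4-{5-[(dimethylamino)methyl]-4-hydroxy-6-oxo-6H-pyran-2-yl}-3-hydroxy-3-phenyl-3,4-dihydronaphthalen-1(2H)-one (Mannich base) | O=C1C[C@](O)(c2ccccc2)[C@@H](c2cc(O)c(CN(C)C)c(=O)o2)c2cccc(OCc3ccccc3)c21 | intermediate (not isolated)
33 | 6-[(1S,2R)-5-(benzyloxy)-2-hydroxy-4-oxo-2-phenyl-1,2,3,4-tetrahydronaphthalen-1-yl]-3-methylidene-2H-pyran-2,4(3H)-dione | O=C1C[C@](O)(c2ccccc2)[C@@H](C2=CC(=O)C(=C)C(=O)O2)c2cccc(OCc3ccccc3)c21 | intermediate (not isolated)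
34 | O,O-dibenzyl wailupemycin H: ring A bears at C6 the (3R,4S)-8-(benzyloxy)-3-hydroxy-1-oxo-3-phenyl-1,2,3,4-tetrahydronaphthalen-4-yl group, ring B the 5-(benzyloxy)-4-hydroxy-2-phenylnaphthalen-1-yl group; the rings are joined C3–CH2–C3 | O=C1C[C@](O)(c2ccccc2)[C@@H](c2cc(O)c(Cc3c(O)cc(-c4c(-c5ccccc5)cc(O)c5c(OCc6ccccc6)cccc45)oc3=O)c(=O)o2)c2cccc(OCc3ccccc3)c21 | intermediate
35 | wailupemycin H: ring A bears at C6 the (3R,4S)-3,8-dihydroxy-1-oxo-3-phenyl-1,2,3,4-tetrahydronaphthalen-4-yl group, ring B the 4,5-dihydroxy-2-phenylnaphthalen-1-yl group; the rings are joined C3–CH2–C3 | O=C1C[C@](O)(c2ccccc2)[C@@H](c2cc(O)c(Cc3c(O)cc(-c4c(-c5ccccc5)cc(O)c5c(O)cccc45)oc3=O)c(=O)o2)c2cccc(O)c21 | target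

## Step count and least certain steps

Total step count: 15. Longest linear sequence: 15 steps (1 to 35 by way of 29, 30 and 34; the line from 1 through 29 directly to 34 and 35 is 14).

Step 7 (key step). What is most likely to go wrong is heterolysis of the C1–O bond of 17, which is benzylic to an oxygen-substituted ring and vinylogous to an enol ether, or 1,4-elimination of the lithium enolate before it is silylated. Either path gives a tethered zwitterion or o-quinodimethane that recloses without memory of C1, so enantiomeric purity, and possibly the cis relationship, would be eroded. The product acid is also prone to acid-assisted loss of the tertiary ether and should be carried on at once. The fallback sets out from 19 of insufficient enantiomeric purity and comes back at 19. It replaces chirality transfer by classical resolution: the acid is crystallised as its salt with one antipode of 1-phenylethylamine, 1-phenylethylammonium (1S,2R)-5-(benzyloxy)-2-[(4-methoxybenzyl)oxy]-2-phenyl-1,2-dihydronaphthalene-1-carboxylate F1, and the acid is then liberated at pH 5. Which amine enantiomer gives the less soluble salt would have to be screened.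

Step 5. The likely failure is poor facial discrimination, because both groups on the ketone are π systems, combined with slow reduction of a hindered, electron-rich carbonyl that lets uncatalysed borane reduction dilute the selectivity. The fallback sets out from 12 and comes back at 16. Luche reduction (NaBH4, CeCl3·7H2O, MeOH, −40 °C) gives the racemic diol rac-1-[2-(benzyloxy)-6-(2-hydroxyethyl)phenyl]-3-[(4-methoxybenzyl)oxy]-3-phenylprop-2-en-1-ol F2. The conditions of step 6 convert it into the racemic lactone rac-8-(benzyloxy)-1-{(E)-2-[(4-methoxybenzyl)oxy]-2-phenylethenyl}isochroman-3-one F3, and the enantiomers are separated by preparative chromatography on a chiral stationary phase to give 16.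

Step 6. The likely failures are oxidation of the secondary benzylic–allylic carbinol back to the enone and ionisation of the 3-alkoxyallyl carbinol (or of the product lactone) at the Lewis-acidic copper centre. The fallback sets out from 12 and comes back at 16. The side chain is raised to the acid level before the fragile carbinol exists, and the acidic CH2 appears only after the ynone is gone.
- The primary alcohol of 12 is oxidised (TEMPO, PhI(OAc)2, MeCN/H2O) to {3-(benzyloxy)-2-[(2E)-3-[(4-methoxybenzyl)oxy]-3-phenylprop-2-enoyl]phenyl}acetic acid F4.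
- Me3SiCHN2 gives the methyl ester F5.
- The reduction of step 5 gives methyl {3-(benzyloxy)-2-[(1S,2E)-1-hydroxy-3-[(4-methoxybenzyl)oxy]-3-phenylprop-2-en-1-yl]phenyl}acetate F6.
- Catalytic K2CO3 in toluene closes F6 to 16.

Step 8. The likely failure is proton transfer in place of addition: the hindered acyl imidazole 21 is deprotonated at the benzylic carbon, which leads to epimerisation or to loss of the β-alkoxide and aromatisation of the ring. The fallback sets out from 19 and comes back at 25; it avoids strong base.
- 1-Chloro-N,N,2-trimethylprop-1-en-1-amine converts 19 under neutral conditions into the acid chloride (1S,2R)-5-(benzyloxy)-2-[(4-methoxybenzyl)oxy]-2-phenyl-1,2-dihydronaphthalene-1-carbonyl chloride F7.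
- 1-Methoxy-1,3-bis(trimethylsilyloxy)buta-1,3-diene (CH2Cl2, −78 °C → rt) is acylated at its terminal carbon to give methyl 5-[(1S,2R)-5-(benzyloxy)-2-[(4-methoxybenzyl)oxy]-2-phenyl-1,2-dihydronaphthalen-1-yl]-3,5-dioxopentanoate F8.
- DBU in toluene closes F8 to 25.

Step 14. The likely failures are scrambling to homo-dimers through reversible Michael addition, attack of the naphthol carbon of 30 on 33, and dehydration of the β-hydroxy ketone on warming. The fallback sets out from 30 and 29 and comes back at 34. The roles are reversed and the electrophile is isolated: 30 and 31 give the Mannich base 6-[5-(benzyloxy)-4-hydroxy-2-phenylnaphthalen-1-yl]-3-[(dimethylamino)methyl]-4-hydroxy-2H-pyran-2-one F9, and MeI converts this into the trimethylammonium iodide F10, which is purified. F10 then reacts with 29 and NaHCO3 in MeCN at room temperature, so that the fragile half is never heated.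

Step 15. The likely failure is over-reduction (aryl ketone, benzylic C–O bond or a pyrone C=C bond) before both benzyl ethers are gone. The fallback sets out from 29 and 30 and comes back at 35. The two halves are debenzylated separately, where each reaction is simpler to follow and the naphthol half has nothing else reducible: 29 gives the free monomer (3R,4S)-3,8-dihydroxy-4-(4-hydroxy-2-oxo-2H-pyran-6-yl)-3-phenyl-3,4-dihydronaphthalen-1(2H)-one F11, and 30 gives 6-(4,5-dihydroxy-2-phenylnaphthalen-1-yl)-4-hydroxy-2H-pyran-2-one F12. F11 and 31 give the Mannich base F13, which is combined with F12 as in step 14 to give 35 directly. The price is that the free naphthalenediol is a more competitive carbon nucleophile.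

## Further compounds

F1 | step 7 | 1-phenylethylammonium (1S,2R)-5-(benzyloxy)-2-[(4-methoxybenzyl)oxy]-2-phenyl-1,2-dihydronaphthalene-1-carboxylate (amine stereochemistry not shown) | C1=C[C@](OCc2ccc(OC)cc2)(c2ccccc2)[C@@H](C([O-])=O)c2cccc(OCc3ccccc3)c12.CC([NH3+])c1ccccc1
F2 | step 5 | rac-(2E)-1-[2-(benzyloxy)-6-(2-hydroxyethyl)phenyl]-3-[(4-methoxybenzyl)oxy]-3-phenylprop-2-en-1-ol | OCCc1cccc(OCc2ccccc2)c1C(O)/C=C(/OCc1ccc(OC)cc1)c1ccccc1
F3 | step 5 | rac-8-(benzyloxy)-1-{(E)-2-[(4-methoxybenzyl)oxy]-2-phenylethenyl}isochroman-3-one | O=C1Cc2cccc(OCc3ccccc3)c2C(/C=C(/OCc2ccc(OC)cc2)c2ccccc2)O1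
F4 | step 6 | {3-(benzyloxy)-2-[(2E)-3-[(4-methoxybenzyl)oxy]-3-phenylprop-2-enoyl]phenyl}acetic acid | OC(=O)Cc1cccc(OCc2ccccc2)c1C(=O)/C=C(/OCc1ccc(OC)cc1)c1ccccc1
F5 | step 6 | methyl {3-(benzyloxy)-2-[(2E)-3-[(4-methoxybenzyl)oxy]-3-phenylprop-2-enoyl]phenyl}acetate | COC(=O)Cc1cccc(OCc2ccccc2)c1C(=O)/C=C(/OCc1ccc(OC)cc1)c1ccccc1
F6 | step 6 | methyl {3-(benzyloxy)-2-[(1S,2E)-1-hydroxy-3-[(4-methoxybenzyl)oxy]-3-phenylprop-2-en-1-yl]phenyl}acetate | COC(=O)Cc1cccc(OCc2ccccc2)c1[C@@H](O)/C=C(/OCc1ccc(OC)cc1)c1ccccc1
F7 | step 8 | (1S,2R)-5-(benzyloxy)-2-[(4-methoxybenzyl)oxy]-2-phenyl-1,2-dihydronaphthalene-1-carbonyl chloride | C1=C[C@](OCc2ccc(OC)cc2)(c2ccccc2)[C@@H](C(Cl)=O)c2cccc(OCc3ccccc3)c12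
F8 | step 8 | methyl 5-[(1S,2R)-5-(benzyloxy)-2-[(4-methoxybenzyl)oxy]-2-phenyl-1,2-dihydronaphthalen-1-yl]-3,5-dioxopentanoate | C1=C[C@](OCc2ccc(OC)cc2)(c2ccccc2)[C@@H](C(=O)CC(=O)CC(=O)OC)c2cccc(OCc3ccccc3)c12
F9 | step 14 | 6-[5-(benzyloxy)-4-hydroxy-2-phenylnaphthalen-1-yl]-3-[(dimethylamino)methyl]-4-hydroxy-2H-pyran-2-one | CN(C)Cc1c(O)cc(-c2c(-c3ccccc3)cc(O)c3c(OCc4ccccc4)cccc23)oc1=O
F10 | step 14 | {6-[5-(benzyloxy)-4-hydroxy-2-phenylnaphthalen-1-yl]-4-hydroxy-2-oxo-2H-pyran-3-yl}-N,N,N-trimethylmethanaminium iodide | C[N+](C)(C)Cc1c(O)cc(-c2c(-c3ccccc3)cc(O)c3c(OCc4ccccc4)cccc23)oc1=O.[I-]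
F11 | step 15 | (3R,4S)-3,8-dihydroxy-4-(4-hydroxy-2-oxo-2H-pyran-6-yl)-3-phenyl-3,4-dihydronaphthalen-1(2H)-one (identical with A1) | O=C1C[C@](O)(c2ccccc2)[C@@H](c2cc(O)cc(=O)o2)c2cccc(O)c21
F12 | step 15 | 6-(4,5-dihydroxy-2-phenylnaphthalen-1-yl)-4-hydroxy-2H-pyran-2-one (identical with A4) | O=c1cc(O)cc(-c2c(-c3ccccc3)cc(O)c3c(O)cccc23)o1
F13 | step 15 | (3R,4S)-4-{5-[(dimethylamino)methyl]-4-hydroxy-6-oxo-6H-pyran-2-yl}-3,8-dihydroxy-3-phenyl-3,4-dihydronaphthalen-1(2H)-one | O=C1C[C@](O)(c2ccccc2)[C@@H](c2cc(O)c(CN(C)C)c(=O)o2)c2cccc(O)c21
A1 | alternative 1 | (3R,4S)-3,8-dihydroxy-4-(4-hydroxy-2-oxo-2H-pyran-6-yl)-3-phenyl-3,4-dihydronaphthalen-1(2H)-one (tetralone–pyrone monomer, free hydroxyls) | O=C1C[C@](O)(c2ccccc2)[C@@H](c2cc(O)cc(=O)o2)c2cccc(O)c21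
A2 | alternative 1 | benzoic acid | OC(=O)c1ccccc1
A3 | alternative 1 | malonic acid | OC(=O)CC(O)=O
A4 | alternative 1 | 6-(4,5-dihydroxy-2-phenylnaphthalen-1-yl)-4-hydroxy-2H-pyran-2-one | O=c1cc(O)cc(-c2c(-c3ccccc3)cc(O)c3c(O)cccc23)o1
A5 | alternative 2 | 4-(benzyloxy)-6-[5-(benzyloxy)-4-hydroxy-2-phenylnaphthalen-1-yl]-2H-pyran-2-one | O=c1cc(OCc2ccccc2)cc(-c2c(-c3ccccc3)cc(O)c3c(OCc4ccccc4)cccc23)o1
A6 | alternative 2 | 1-[2-(benzyloxy)phenyl]-2-[dimethyl(oxo)-λ6-sulfanylidene]ethan-1-one (aroyl sulfoxonium ylide) | CS(C)(=O)=CC(=O)c1ccccc1OCc1ccccc1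
A7 | alternative 2 | 4-(benzyloxy)-6-(phenylethynyl)-2H-pyran-2-one | O=c1cc(OCc2ccccc2)cc(C#Cc2ccccc2)o1
A8 | alternative 3 | di-tert-butyl 2-{3-[4,5-bis(benzyloxy)-2-phenylnaphthalen-1-yl]prop-2-ynoyl}-4-{4-[3-(benzyloxy)-2-bromophenyl]but-2-ynoyl}pentanedioate (configuration at the two α-carbons irrelevant) | CC(C)(C)OC(=O)C(CC(C(=O)OC(C)(C)C)C(=O)C#Cc1c(-c2ccccc2)cc(OCc2ccccc2)c2c(OCc3ccccc3)cccc12)C(=O)C#CCc1cccc(OCc2ccccc2)c1Br
A9 | alternative 3 | di-tert-butyl glutarate | CC(C)(C)OC(=O)CCCC(=O)OC(C)(C)C
A10 | alternative 3 | 3-[4,5-bis(benzyloxy)-2-phenylnaphthalen-1-yl]prop-2-ynoyl chloride | O=C(Cl)C#Cc1c(-c2ccccc2)cc(OCc2ccccc2)c2c(OCc3ccccc3)cccc12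
A11 | alternative 3 | 4-[3-(benzyloxy)-2-bromophenyl]but-2-ynoyl chloride | O=C(Cl)C#CCc1cccc(OCc2ccccc2)c1Br
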